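**Retrosynthetic overview**
- Last bond: the C13–O ether bond of the spiro tetrahydrofuran, closed by adding the C9 tertiary hydroxyl to the α-carbon of a (12E)-alkylidene butyrolactone (key C–O step; sets C13).
- The alkylidene lactone comes from a C12 aldehyde by Wittig reaction; C11–C12 come from vinyl addition to a C9 ketone, and a tethered hydroboration then sets 5-H and 6-OH on a C5=C6 alkene.
- The C8 methyl comes from α-methylenation and convex-face hydrogenation; C5=C6 from dehydration of an aldol carbinol; the δ-lactone (C19 carbonyl, C20 OCH2) from lactonisation.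
- Ring A with C4, C5 and C10 comes from an enantioselective, desymmetrising copper hydride reductive aldol cyclisation of a 2,2-disubstituted cyclohexane-1,3-dione (ring B).
- Ring order: B (bought) → A → δ-lactone → spiro tetrahydrofuran onto the bought butyrolactone ring.

Locants: labdane locants of the target are used throughout (ring A = C1–C5, C10; ring B = C5–C10; C11–C16 = side chain and butyrolactone, C16 its carbonyl, C15 its OCH2; C17 on C8; C18 methyl and C19 carbonyl on C4; C20 = OCH2 on C10); β is the face that carries C20.

Assumption: the target is exactly the isomer encoded by the SMILES, (4S,5S,6R,8R,9R,10S,13R), with H-5, C19, C20, 6-OH and C11 on the β face and C17 and the ether oxygen on the α face (cis A/B fusion); each of the two chiral catalysts (steps 5 and 13) is defined as the enantiomer that favours this isomer, and the sense is checked in the first run.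

Step 1
Reactants: 1 cyclohexane-1,3-dione; 2 acrolein
Product: 3 3-(2,6-dioxocyclohexyl)propanal (handled as its cyclic enol hemiacetal tautomer)
Conditions: H2O, rt
Reagents that add atoms: none
Why: Michael addition of the acidic 1,3-dione to acrolein in water, where ring closure of the mono-adduct to its enol hemiacetal masks the dione and limits a second addition; no stereocentre is formed.

Step 2
Reactants: 3 3-(2,6-dioxocyclohexyl)propanal; 4 ethyl 2-(triphenylphosphoranylidene)propanoate
Product: 5 ethyl (2E)-5-(2,6-dioxocyclohexyl)-2-methylpent-2-enoate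
Conditions: 4 (2.2 equiv), PhMe, 80 °C; 1 M HCl wash
Reagents that add atoms: none
Why: Wittig olefination of the aldehyde (free from the hemiacetal by ring–chain tautomerism) with a stabilised α-branched ylide gives the (E)-trisubstituted enoate and leaves the ketones alone; the excess ylide covers protonation by the enolic dione.

Step 3
Reactants: 5 ethyl (2E)-5-(2,6-dioxocyclohexyl)-2-methylpent-2-enoate
Product: 6 ethyl (2E)-5-[1-(hydroxymethyl)-2,6-dioxocyclohexyl]-2-methylpent-2-enoate
Conditions: 37% aq. CH2O, THF, rt
Reagents that add atoms: formaldehyde, C=O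
Why: aldol addition (hydroxymethylation) of the 2-monosubstituted 1,3-dione to formaldehyde makes C10 quaternary and brings in C20 already oxygenated, while the two ring carbonyls stay equivalent, so no stereocentre exists yet.

Step 4
Reactants: 6 ethyl (2E)-5-[1-(hydroxymethyl)-2,6-dioxocyclohexyl]-2-methylpent-2-enoate
Product: 7 ethyl (2E)-5-[1-(tert-butyldimethylsilyloxymethyl)-2,6-dioxocyclohexyl]-2-methylpent-2-enoate
Conditions: TBSCl, imidazole, DMF, 0 °C to rt
Reagents that add atoms: tert-butyldimethylsilyl chloride, CC(C)(C)[Si](C)(C)Cl
Why: silylation of the primary neopentyl alcohol under mild base blocks retro-aldol loss of formaldehyde and keeps the hydroxyl away from the copper catalyst and silane of the next step.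

Step 5
Reactants: 7 ethyl (2E)-5-[1-(tert-butyldimethylsilyloxymethyl)-2,6-dioxocyclohexyl]-2-methylpent-2-enoate
Product: 9 ethyl 5β-hydroxy-4α-methyl-9-oxo-10β-(tert-butyldimethylsilyloxymethyl)-cis-decalin-4β-carboxylate, via silyl aldolate 8 (not isolated)
Conditions: Cu(OAc)2·H2O (5 mol%), DTBM-SEGPHOS (5.5 mol%, enantiomer chosen for the 10R ketol), (EtO)2MeSiH (2 equiv), PhMe, 0 °C to rt; then 1 M HCl, THF, 0 °C (brief)
Reagents that add atoms: none
Why: catalytic enantioselective desymmetrising reductive aldol cyclisation, in which the ligated copper hydride (monovalent copper) adds hydride to C3 of the enoate and the copper enolate closes ring A onto one of the two enantiotopic ketones through a chelated Zimmerman–Traxler transition state, so the ligand picks the ketone (fixing C10) and the chelate puts the ester (C19), the new C5 hydroxyl and the CH2OTBS arm on one face of a cis-fused ketol (fixing C4 and C5).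

Step 6
Reactants: 9 ethyl 5β-hydroxy-4α-methyl-9-oxo-10β-(tert-butyldimethylsilyloxymethyl)-cis-decalin-4β-carboxylate
Product: 11 5β-hydroxy-4α-methyl-9-oxo keto lactone (δ-lactone from C19 carbonyl to C20 oxygen), via hydroxy ester 10 (not isolated)
Conditions: HF (48% aq.), MeCN, 0 °C to rt; then TsOH·H2O (cat.), PhMe, 80 °C
Reagents that add atoms: none
Why: desilylation followed by acid-catalysed intramolecular transesterification (lactonisation), which is possible only because C19 and C20 are cis and can sit 1,3-diaxial on the ring A chair; no new stereocentre is formed and the bridge locks ring A.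

Step 7
Reactants: 11 5β-hydroxy-4α-methyl-9-oxo keto lactone
Product: 13 8-methylene keto lactone (exocyclic enone C8=C17), via Mannich base 12 (not isolated)
Conditions: (CH2O)n, PhNHMe·CF3CO2H, THF, reflux
Reagents that add atoms: formaldehyde (from paraformaldehyde), C=O
Why: direct Mannich-type α-methylenation, regiospecific because the C9 ketone can enolise only toward C8 (C10 is quaternary) and mild enough in weak acid to spare the tertiary aldol hydroxyl from retro-aldol cleavage.

Step 8
Reactants: 13 8-methylene keto lactone
Product: 14 8α-methyl keto lactone (8β-H)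
Conditions: H2 (1 atm), Pd/C (5%), EtOAc, rt, short contact time
Reagents that add atoms: none
Why: heterogeneous catalytic hydrogenation of the exocyclic enone C=C from the convex β face of the cis-fused, lactone-locked ring system (the α face is covered by the axial C1 methylene of ring A), giving 8β-H and 8α-CH3 under kinetic control.

Step 9
Reactants: 14 8α-methyl keto lactone
Product: 15 8α-methyl-9-oxo-Δ5-alkene lactone (C5=C6)
Conditions: SOCl2, pyridine, CH2Cl2, −20 to 0 °C
Reagents that add atoms: none
Why: dehydration of the tertiary alcohol through its chlorosulfite by E2 loss of the anti-periplanar axial H-6, the only possible direction because C4 and C10 are quaternary; the C5 stereocentre is removed on purpose and reset in step 11.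

Step 10
Reactants: 15 8α-methyl-9-oxo-Δ5-alkene lactone; 16 vinylmagnesium bromide
Product: 17 9α-hydroxy-9β-vinyl-8α-methyl-Δ5-alkene lactone
Conditions: CeCl3 (anhydrous), THF, −78 °C; then H2O
Reagents that add atoms: none
Why: organocerium 1,2-addition (Grignard reagent transmetallated to cerium to suppress enolisation and C8 epimerisation) to the hindered ketone, the vinyl group entering from the β face anti to the adjacent 8α-methyl and the C1 methylene, which sets C9 with C11 β and the hydroxyl α.

Step 11
Reactants: 17 9α-hydroxy-9β-vinyl-8α-methyl-Δ5-alkene lactone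
Product: 19 5β-H 6β,9α,12-triol lactone, via cyclic borane 18 (not isolated)
Conditions: BH3·THF (1.5 equiv), THF, 0 °C to rt; then H2O2 (30%), aq. NaHCO3, 0 °C
Reagents that add atoms: hydrogen peroxide, OO
Why: hydroboration–oxidation in which the vinyl group reacts first (anti-Markovnikov) and the resulting β-held alkylborane delivers B–H intramolecularly to the β face of C5=C6 (tethered, cyclic hydroboration, boron to the less substituted C6), so syn addition and oxidation with retention give 5β-H and 6β-OH (cis ring fusion), the α face being shielded as well by the 8α-methyl and the ring A bridge.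

Step 12
Reactants: 19 5β-H 6β,9α,12-triol lactone; 20 3-(triphenylphosphoranylidene)oxolan-2-one
Product: 22 (12E)-alkylidene butyrolactone diol, via aldehyde 21 (not isolated)
Conditions: TEMPO (10 mol%), PhI(OAc)2 (1.1 equiv), CH2Cl2, rt; then 20 (2.5 equiv), 40 °C
Reagents that add atoms: none
Why: nitroxyl-catalysed oxidation selective for the primary alcohol over the secondary and tertiary ones, followed in the same flask by Wittig olefination with the stabilised lactone ylide before the β-hydroxy aldehyde can dehydrate; the alkene geometry (E expected) is lost in the next step.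

Step 13
Reactants: 22 (12E)-alkylidene butyrolactone diol
Product: 23 target, (4S,5S,6R,8R,9R,10S,13R)-6β-hydroxy-9α,13-epoxy-5β-H-labdane-19,20:16,15-diolide
Conditions: N,N'-bis(3,5-di-tert-butylsalicylidene)-trans-1,2-cyclohexanediaminocobalt (C36H52CoN2O2, 5 mol%, matched enantiomer), N-fluoro-2,4,6-trimethylpyridinium tetrafluoroborate (1.5 equiv), PhSiH3 (1.5 equiv), PhCF3, 0 °C to rt
Reagents that add atoms: none
Why: Proposed new method: a cobalt hydride (trivalent cobalt), formed from the divalent cobalt salen complex, the N-fluoropyridinium oxidant and PhSiH3, transfers a hydrogen atom to C12 of the electron-poor alkylidene lactone, the tertiary α-acyl radical at C13 is captured by cobalt and oxidised to an alkyl–cobalt electrophile (tetravalent cobalt), and the C9 tertiary hydroxyl displaces cobalt in a 5-exo closure that forms the C13–O bond with anti-Michael regiochemistry (O to the α-carbon, H to the β-carbon) and the quaternary spiro centre; C13 is set in this closure, which should turn the planar carbonyl arm (C16) to the open C8 side and the C14 methylene toward C10, away from the C20 methylene and its oxygen, giving (13R), with the chiral salen ligand chosen to reinforce this bias; the closest known reactions are cobalt-salen hydrogen-atom-transfer/radical–polar crossover hydroalkoxylation of unactivated alkenes and Mukaiyama-type α-hydroxylation of α,β-unsaturated esters, neither of which has been used to add a tethered alcohol to the α-carbon of an alkylidene lactone.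

**Compound list**
1 | cyclohexane-1,3-dione | O=C1CCCC(=O)C1 | starting material
2 | acrolein (prop-2-enal) | C=CC=O | starting material
3 | 3-(2,6-dioxocyclohexyl)propanal (in equilibrium with its cyclic enol hemiacetal) | O=CCCC1C(=O)CCCC1=O | intermediate
4 | ethyl 2-(triphenylphosphoranylidene)propanoate | CCOC(=O)C(C)=P(c1ccccc1)(c1ccccc1)c1ccccc1 | starting material
5 | ethyl (2E)-5-(2,6-dioxocyclohexyl)-2-methylpent-2-enoate | CCOC(=O)/C(C)=C/CCC1C(=O)CCCC1=O | intermediate
6 | ethyl (2E)-5-[1-(hydroxymethyl)-2,6-dioxocyclohexyl]-2-methylpent-2-enoate | CCOC(=O)/C(C)=C/CCC1(CO)C(=O)CCCC1=O | intermediate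
7 | ethyl (2E)-5-[1-(tert-butyldimethylsilyloxymethyl)-2,6-dioxocyclohexyl]-2-methylpent-2-enoate | CCOC(=O)/C(C)=C/CCC1(CO[Si](C)(C)C(C)(C)C)C(=O)CCCC1=O | intermediate
8 | silyl aldolate: 5-O-diethoxy(methyl)silyl ether of 9 | O=C1CCC[C@@]2(O[Si](C)(OCC)OCC)[C@]1(CO[Si](C)(C)C(C)(C)C)CCC[C@]2(C)C(=O)OCC | intermediate
9 | ethyl 5β-hydroxy-4α-methyl-9-oxo-10β-(tert-butyldimethylsilyloxymethyl)-cis-decalin-4β-carboxylate (ester, 5-OH and CH2OTBS all cis) | O=C1CCC[C@@]2(O)[C@]1(CO[Si](C)(C)C(C)(C)C)CCC[C@]2(C)C(=O)OCC | intermediate
10 | hydroxy ester: ethyl 5β-hydroxy-10β-(hydroxymethyl)-4α-methyl-9-oxo-cis-decalin-4β-carboxylate | O=C1CCC[C@@]2(O)[C@]1(CO)CCC[C@]2(C)C(=O)OCC | intermediate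
11 | keto lactone: 5β-hydroxy-4α-methyl-9-oxo decalin bridged on the β face by C19(=O)–O–C20H2 between C4 and C10 | O=C1CCC[C@@]2(O)[C@]13CCC[C@]2(C)C(=O)OC3 | intermediate
12 | Mannich base: 8-[(N-methylanilino)methyl] derivative of 11 (C8 epimers) | O=C1C(CN(C)c4ccccc4)CC[C@@]2(O)[C@]13CCC[C@]2(C)C(=O)OC3 | intermediate
13 | 8-methylene keto lactone (exocyclic enone C8=C17; 5β-OH) | O=C1C(=C)CC[C@@]2(O)[C@]13CCC[C@]2(C)C(=O)OC3 | intermediate
14 | 8α-methyl keto lactone (8β-H; 5β-OH) | O=C1[C@H](C)CC[C@@]2(O)[C@]13CCC[C@]2(C)C(=O)OC3 | intermediate
15 | 8α-methyl-9-oxo-Δ5-alkene lactone (C5=C6) | O=C1[C@H](C)CC=C2[C@]13CCC[C@]2(C)C(=O)OC3 | intermediate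
16 | vinylmagnesium bromide | C=C[Mg]Br | starting material
17 | 9α-hydroxy-9β-vinyl-8α-methyl-Δ5-alkene lactone | C=C[C@@]1(O)[C@H](C)CC=C2[C@]13CCC[C@]2(C)C(=O)OC3 | intermediate
18 | cyclic borane: B–H bridging C12 and C6 (β), 5β-H | [BH]1CC[C@@]2(O)[C@H](C)C[C@@H]1[C@H]1[C@]23CCC[C@]1(C)C(=O)OC3 | intermediate
19 | triol lactone: 5β-H, 6β-OH, 9α-OH, 9β-(2-hydroxyethyl), 8α-methyl | OCC[C@@]1(O)[C@H](C)C[C@@H](O)[C@H]2[C@]13CCC[C@]2(C)C(=O)OC3 | intermediate
20 | 3-(triphenylphosphoranylidene)oxolan-2-one | O=C1OCCC1=P(c1ccccc1)(c1ccccc1)c1ccccc1 | starting material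
21 | aldehyde: 9β-(2-oxoethyl) analogue of 19 | O=CC[C@@]1(O)[C@H](C)C[C@@H](O)[C@H]2[C@]13CCC[C@]2(C)C(=O)OC3 | intermediate
22 | (12E)-alkylidene butyrolactone diol: 9β-[(2E)-2-(2-oxooxolan-3-ylidene)ethyl], 6β-OH, 9α-OH | O=C1OCC/C1=C\C[C@@]2(O)[C@H](C)C[C@@H](O)[C@H]3[C@]24CCC[C@]3(C)C(=O)OC4 | intermediate
23 | CNP0393616.2, (4S,5S,6R,8R,9R,10S,13R)-6β-hydroxy-9α,13-epoxy-5β-H-labdane-19,20:16,15-diolide | C[C@@H]1C[C@@H](O)[C@H]2[C@]3(CCC[C@]2(C)C(=O)OC3)[C@@]12CC[C@]1(CCOC1=O)O2 | target

**Step count and risks**
Total steps: 13. Longest linear sequence: 13 steps (from 1).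

Three steps most likely to fail:

Step 5 (reductive aldol). The copper hydride may reduce a ring ketone before the hindered enoate, or the tetrasubstituted enolate may close with poor enantio- or diastereoselectivity. The fallback sets out from 7 and comes back at 9, and moves the desymmetrisation from the C–C bond formation to a ketone reduction. A Corey–Bakshi–Shibata reduction (2-methyl-CBS-oxazaborolidine, catecholborane, catalyst enantiomer chosen so that the carbonyl destined to become C9 is reduced) gives the mono-reduced hydroxy ketone F1. The one remaining ketone is then the only aldol acceptor, so an achiral copper hydride, [(Ph3P)CuH]6 with a silane, closes ring A under substrate control to the C9 carbinol analogue of the ketol F2. Dess–Martin oxidation of the secondary C9 alcohol, with the tertiary C5 alcohol untouched, gives 9.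

Step 8 (C8 methyl). The 8α-methyl ketone is the less stable epimer, and palladium may isomerise the enone or epimerise C8. The fallback sets out from 11 and comes back at 14, bypassing 13. Deprotonation of 11 with LiN(iPr)2 (2.2 equiv, alkoxide plus C8 enolate) and methylation with MeI on the convex face gives the 8β-methyl ketone F3. F3 is enolised again with LiN(iPr)2 and the enolate is protonated kinetically from the convex β face with a hindered proton donor (2,6-di-tert-butyl-4-methylphenol, −78 °C), which gives 14.

Step 13 (proposed new ether closure). The C13 radical may simply be reduced to the saturated lactone, or the closure may give the C13 epimer. The fallback sets out from 22 and comes back at 23 using known chemistry. Hydrogenation of C12=C13 (H2, Pd/C) gives the saturated butyrolactone F4. Its lithium enolate, made with excess LiN(iPr)2 (the two hydroxyls as alkoxides), is brominated with 1,2-dibromotetrachloroethane to the α-bromo lactone F5. The ether is then closed by silver-assisted intramolecular O-alkylation of the C9 hydroxyl (AgOSO2CF3, 2,6-di-tert-butylpyridine, CH2Cl2), a Williamson-type etherification at an α-halo ester, giving 23; C13 is again set in the ring closure and the epimer, if formed, is separated.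

Further compounds
F1 | step 5 | ethyl (2E)-5-[1-(tert-butyldimethylsilyloxymethyl)-2-hydroxy-6-oxocyclohexyl]-2-methylpent-2-enoate (quaternary carbon configured as C10 of 9; carbinol configuration immaterial) | CCOC(=O)/C(C)=C/CC[C@]1(CO[Si](C)(C)C(C)(C)C)C(O)CCCC1=O
F2 | step 5 | C9 carbinol analogue of 9 (9-hydroxy in place of 9-oxo; carbinol configuration immaterial) | OC1CCC[C@@]2(O)[C@]1(CO[Si](C)(C)C(C)(C)C)CCC[C@]2(C)C(=O)OCC
F3 | step 8 | 8β-methyl keto lactone (C8 epimer of 14) | O=C1[C@@H](C)CC[C@@]2(O)[C@]13CCC[C@]2(C)C(=O)OC3
F4 | step 13 | saturated butyrolactone: 12,13-dihydro derivative of 22 (C13 epimers) | O=C1OCCC1CC[C@@]2(O)[C@H](C)C[C@@H](O)[C@H]3[C@]24CCC[C@]3(C)C(=O)OC4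
F5 | step 13 | α-bromo lactone: 13-bromo derivative of F4 (C13 epimers) | O=C1OCCC1(Br)CC[C@@]2(O)[C@H](C)C[C@@H](O)[C@H]3[C@]24CCC[C@]3(C)C(=O)OC4
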